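The naphthazarin core (oxygen on C1, C4, C5 and C8) is the double enol of a cis-4a,8a-dihydronaphthalene-1,4,5,8-tetraone, so cutting C4a–C5 and C8a–C8 leaves a 2-substituted 1,4-benzoquinone (C1–C4, C4a, C8a) and a symmetrical C4 bisketene unit (C5–C8); naphthazarin tautomers interconvert fast, so it does not matter which ring ends up carrying the side chain.
Behind the quinone stands its hydroquinone dimethyl ether; further cuts are the butyrate C–O bond at C1' and the C2–C1' bond (aryllithium plus the Weinreb amide of 4-methylpent-3-enoic acid).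
Forward: ring one is bought as 2-bromo-1,4-dimethoxybenzene, the C6 chain is attached by acylation, the ketone is reduced, the alcohol butyrylated and the arene oxidised to the quinone; ring two is closed last by [4+2] annulation with 2,5-bis(trimethylsilyloxy)furan and tautomerisation, with no phenol protection and no late oxidation.
Stereochemistry: the single stereocentre C1' (R) is set by Brown reduction of the aryl ketone with (+)-Ipc2BCl and no bond to it is made or broken afterwards; the centres of the cycloadduct vanish on aromatisation.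

Key step: step 7

Remark: "butylshikonin" is read as shikonin n-butanoate (butyrylshikonin), the (R)-ester of the SMILES string; ring atoms are numbered as in 1,4-naphthoquinone and C1' is the side-chain carbinol carbon.

Step 1
Reactants: 1 4-methylpent-3-enoic acid
Product: 3 N-methoxy-N-methyl-4-methylpent-3-enamide, via 1-(4-methylpent-3-enoyl)imidazole 2 (not isolated)
Conditions: CDI (1.1 equiv), CH2Cl2, 0 °C to rt; then MeNH(OMe)·HCl (1.2 equiv), rt
Reagents that add atoms: N,O-dimethylhydroxylamine hydrochloride, CNOC.Cl
Why: Weinreb amide synthesis through the acyl imidazolide (loss of CO2, then aminolysis) needs no strong base, so the trisubstituted β,γ-alkene should not move into conjugation.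

Step 2
Reactants: 4 2-bromo-1,4-dimethoxybenzene; 3 N-methoxy-N-methyl-4-methylpent-3-enamide
Product: 7 1-(2,5-dimethoxyphenyl)-4-methylpent-3-en-1-one, via 2,5-dimethoxyphenyllithium 5 (not isolated), via chelated tetrahedral lithium adduct 6 (not isolated)
Conditions: n-BuLi (1.05 equiv), THF, −78 °C; then 3, −78 °C; sat. aq. NH4Cl at −78 °C
Reagents that add atoms: none
Why: Bromine–lithium exchange followed by Weinreb ketone synthesis stops at the ketone because the chelated adduct 6 survives until the quench, and the cold buffered work-up should keep the alkene β,γ.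

Step 3
Reactants: 7 1-(2,5-dimethoxyphenyl)-4-methylpent-3-en-1-one
Product: 8 (R)-1-(2,5-dimethoxyphenyl)-4-methylpent-3-en-1-ol
Conditions: (+)-Ipc2BCl [(+)-DIP-Cl, 1.4 equiv], THF, −25 °C; then HN(CH2CH2OH)2, Et2O, rt
Reagents that add atoms: none
Why: In this Brown asymmetric reduction the reagent transfers a β-hydride of an isopinocampheyl group through a boat-like six-membered transition state with the aryl group in the position of the large substituent, which by analogy with acetophenone-type ketones should deliver hydride to the Si face and give the (R)-carbinol; absolute configuration and enantiomeric purity are to be checked here (Mosher esters, chiral HPLC).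

Step 4
Reactants: 8 (R)-1-(2,5-dimethoxyphenyl)-4-methylpent-3-en-1-ol; 9 butyric anhydride
Product: 10 (R)-1-(2,5-dimethoxyphenyl)-4-methylpent-3-enyl butyrate
Conditions: Et3N, DMAP (cat.), CH2Cl2, 0 °C to rt
Reagents that add atoms: none
Why: DMAP-catalysed acyl transfer through the N-acylpyridinium ion esterifies the secondary alcohol at oxygen, so the C1'–O bond and the configuration stay as they are.

Step 5
Reactants: 10 (R)-1-(2,5-dimethoxyphenyl)-4-methylpent-3-enyl butyrate
Product: 11 2-[(R)-1-butyryloxy-4-methylpent-3-enyl]-1,4-benzoquinone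
Conditions: (NH4)2Ce(NO3)6 (2.5 equiv), MeCN/H2O, 0 °C, about 10 min
Reagents that add atoms: water, O
Why: Oxidative demethylation by tetravalent cerium goes through the arene radical cation, water adds at the two methoxy-bearing carbons and methanol leaves; the dimethoxyarene is oxidised more easily than the trisubstituted alkene, and the short cold contact should spare the ester and C1'.

Step 6
Reactants: 12 succinic anhydride
Product: 13 2,5-bis(trimethylsilyloxy)furan
Conditions: TMSCl (2.4 equiv), Et3N (2.6 equiv), ZnCl2 (cat.), MeCN, rt; filtration under Ar, distillation, used fresh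
Reagents that add atoms: chlorotrimethylsilane, C[Si](C)(C)Cl
Why: Double enol silylation of the anhydride (soft enolisation with Et3N) gives the aromatic disiloxyfuran, a known bisketene equivalent that must be kept free of moisture.

Step 7
Reactants: 11 2-[(R)-1-butyryloxy-4-methylpent-3-enyl]-1,4-benzoquinone; 13 2,5-bis(trimethylsilyloxy)furan
Product: 16 butylshikonin, via oxa-bridged cycloadduct 14 (not isolated), via dihydronaphthalenetetraone 15 (not isolated)
Conditions: 13 (1.05 equiv), PhMe, −40 °C to rt; then 0.5 M aq. HCl/THF, 0 °C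
Reagents that add atoms: none
Why: The electron-rich disiloxyfuran 13 adds across the unsubstituted C=C bond of quinone 11 (its C5=C6, the future C4a–C8a) in a normal-demand Diels–Alder reaction, or by Mukaiyama–Michael addition and ring closure, which makes the same two bonds C4a–C5 and C8a–C8 and gives the 7-oxanorbornene 14. The closest known reaction type is the cycloaddition of 2,5-bis(silyloxy)furans with quinones and other electron-poor dienophiles, whose adducts collapse to 1,4-dioxygenated six-membered rings. The new carbocycle (C4a, C5–C8, C8a) closes by [4+2] cycloaddition; on mild acid work-up the bridgehead bis-silyl ketal of 14 opens with loss of hexamethyldisiloxane to the ene-dione 15, whose two ring-fusion hydrogens move to oxygen, driven by aromatisation and two peri hydrogen bonds, so the sequence is redox-neutral. The four sp3 centres of 14 are not controlled and are all erased, while C1' is a spectator. Only site selectivity between the two quinone C=C bonds is needed, and the branched alkyl substituent at C2 secures it by shielding and slightly deactivating C2=C3; regiochemistry is void because the diene is symmetrical. One equivalent of diene, low temperature, a non-polar solvent and no Lewis acid should limit electron transfer and a second addition to the product.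

Compound list
1 | 4-methylpent-3-enoic acid | CC(C)=CCC(=O)O | starting material
2 | 1-(4-methylpent-3-enoyl)imidazole (not isolated) | CC(C)=CCC(=O)n1ccnc1 | intermediate
3 | N-methoxy-N-methyl-4-methylpent-3-enamide | CC(C)=CCC(=O)N(C)OC | intermediate
4 | 2-bromo-1,4-dimethoxybenzene | COc1ccc(OC)c(Br)c1 | starting material
5 | (2,5-dimethoxyphenyl)lithium (not isolated) | COc1ccc(OC)c([Li])c1 | intermediate
6 | lithium 1-(2,5-dimethoxyphenyl)-1-[methoxy(methyl)amino]-4-methylpent-3-en-1-olate, the chelated tetrahedral adduct (not isolated; new carbon not defined) | COc1ccc(OC)c(C(O[Li])(CC=C(C)C)N(C)OC)c1 | intermediate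
7 | 1-(2,5-dimethoxyphenyl)-4-methylpent-3-en-1-one | COc1ccc(OC)c(C(=O)CC=C(C)C)c1 | intermediate
8 | (R)-1-(2,5-dimethoxyphenyl)-4-methylpent-3-en-1-ol | O[C@H](CC=C(C)C)c1cc(OC)ccc1OC | intermediate
9 | butyric anhydride | CCCC(=O)OC(=O)CCC | starting material
10 | (R)-1-(2,5-dimethoxyphenyl)-4-methylpent-3-enyl butyrate | CCCC(=O)O[C@H](CC=C(C)C)c1cc(OC)ccc1OC | intermediate
11 | 2-[(R)-1-butyryloxy-4-methylpent-3-enyl]-1,4-benzoquinone | CCCC(=O)O[C@H](CC=C(C)C)C1=CC(=O)C=CC1=O | intermediate
12 | succinic anhydride | O=C1CCC(=O)O1 | starting material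
13 | 2,5-bis(trimethylsilyloxy)furan | C[Si](C)(C)Oc1ccc(O[Si](C)(C)C)o1 | intermediate
14 | (R)-1-[5,8-epoxy-1,4-dioxo-5,8-bis(trimethylsilyloxy)-1,4,4a,5,8,8a-hexahydronaphthalen-2-yl]-4-methylpent-3-enyl butyrate, the oxa-bridged cycloadduct (not isolated; C4a, C5, C8, C8a a transient mixture) | CCCC(=O)O[C@H](CC=C(C)C)C1=CC(=O)C2C(C1=O)C3(O[Si](C)(C)C)C=CC2(O[Si](C)(C)C)O3 | intermediate
15 | (R)-1-(1,4,5,8-tetraoxo-1,4,4a,5,8,8a-hexahydronaphthalen-2-yl)-4-methylpent-3-enyl butyrate, the dihydronaphthalenetetraone (not isolated; cis ring fusion, C4a and C8a not defined) | CCCC(=O)O[C@H](CC=C(C)C)C1=CC(=O)C2C(C1=O)C(=O)C=CC2=O | intermediate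
16 | butylshikonin, (R)-1-(5,8-dihydroxy-1,4-dioxo-1,4-dihydronaphthalen-2-yl)-4-methylpent-3-enyl butyrate | CCCC(=O)O[C@H](CC=C(C)C)C1=CC(=O)c2c(O)ccc(O)c2C1=O | target

Total steps: 7. Longest linear sequence: 6 steps (steps 1, 2, 3, 4, 5 and 7, from acid 1); step 6 is a one-step side branch.

Steps most likely to fail

Step 7. Electron transfer from the diene to the quinone, or the enol stage of a stepwise Michael pathway, may put the side-chain ring at the hydroquinone level, from which butyrate is expelled through a quinone methide; the quinone ring of the product may also take up a second diene. Fallback: the ester is introduced after the annulation. Setting out from alcohol 8, silylation (TBSCl, imidazole, DMF) gives (R)-tert-butyl{[1-(2,5-dimethoxyphenyl)-4-methylpent-3-enyl]oxy}dimethylsilane F1. Oxidative demethylation as in step 5 gives 2-[(R)-1-(tert-butyldimethylsilyloxy)-4-methylpent-3-enyl]-1,4-benzoquinone F2, whose silyloxy group is a poor leaving group. Annulation with 13 as in step 7 should pass through the oxa-bridged cycloadduct F3 and the dihydronaphthalenetetraone F4, neither isolated, to O-(tert-butyldimethylsilyl)shikonin F5. HF·pyridine in THF at 0 °C releases shikonin F6. Steglich esterification with butyric acid, DCC and DMAP, which acylates the side-chain hydroxyl in preference to the hydrogen-bonded peri phenols, comes back to the route at 16.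

Step 5. The arene radical cation may couple to biaryl diquinones, the oxidant may attack the trisubstituted alkene, or the benzylic position may be over-oxidised. Fallback: the quinone is released from a para-methoxyphenol, which needs only a mild two-electron oxidant; its free hydroxyl is meta to the side chain, so no ortho-quinone methide can form. Setting out from Weinreb amide 3, commercial 3-bromo-4-methoxyphenol is silylated (TBSCl, imidazole) to (3-bromo-4-methoxyphenoxy)(tert-butyl)dimethylsilane F7. Bromine–lithium exchange (n-BuLi, THF, −78 °C) gives [5-(tert-butyldimethylsilyloxy)-2-methoxyphenyl]lithium F8, which adds to 3 to form the chelated tetrahedral lithium adduct F9 and, after a cold NH4Cl quench, 1-[5-(tert-butyldimethylsilyloxy)-2-methoxyphenyl]-4-methylpent-3-en-1-one F10. Reduction as in step 3 should give (R)-1-[5-(tert-butyldimethylsilyloxy)-2-methoxyphenyl]-4-methylpent-3-en-1-ol F11, and acylation as in step 4 gives (R)-1-[5-(tert-butyldimethylsilyloxy)-2-methoxyphenyl]-4-methylpent-3-enyl butyrate F12. Buffered desilylation (TBAF, AcOH, THF, 0 °C) gives (R)-1-(5-hydroxy-2-methoxyphenyl)-4-methylpent-3-enyl butyrate F13. PhI(OAc)2 in aqueous MeCN at 0 °C then oxidises the phenol with loss of methanol and comes back to the route at quinone 11.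

Step 3. Enantioselectivity may be insufficient, because the ortho-methoxyaryl group and the homoallylic chain differ less in size than phenyl and methyl, and the Lewis-acidic boron reagent may isomerise the β,γ-alkene. Fallback: the stereocentre is made by C–C bond formation, not by reduction. Setting out from bromide 4 through aryllithium 5, a quench with DMF gives, via the lithium hemiaminal alkoxide lithium (2,5-dimethoxyphenyl)(dimethylamino)methanolate F14, 2,5-dimethoxybenzaldehyde F15 (which can also be bought). Brown asymmetric allylboration with the B-allyldiisopinocampheylborane made from (+)-Ipc2BOMe (from (−)-α-pinene) and allylMgBr (Et2O, −78 °C; NaOH/H2O2 work-up) should, by analogy with benzaldehyde, give (R)-1-(2,5-dimethoxyphenyl)but-3-en-1-ol F16. Cross-metathesis with excess 2-methyl-2-butene and the second-generation Grubbs catalyst (H2IMes)(PCy3)Cl2Ru=CHPh in CH2Cl2 at 40 °C installs the trisubstituted alkene with loss of propene and comes back to the route at alcohol 8.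

Further compounds
F1 | step 7 | (R)-tert-butyl{[1-(2,5-dimethoxyphenyl)-4-methylpent-3-enyl]oxy}dimethylsilane | CC(C)(C)[Si](C)(C)O[C@H](CC=C(C)C)c1cc(OC)ccc1OC
F2 | step 7 | 2-[(R)-1-(tert-butyldimethylsilyloxy)-4-methylpent-3-enyl]-1,4-benzoquinone | CC(C)(C)[Si](C)(C)O[C@H](CC=C(C)C)C1=CC(=O)C=CC1=O
F3 | step 7 | oxa-bridged cycloadduct of F2 and 13 (new ring centres not defined) | CC(C)(C)[Si](C)(C)O[C@H](CC=C(C)C)C1=CC(=O)C2C(C1=O)C3(O[Si](C)(C)C)C=CC2(O[Si](C)(C)C)O3
F4 | step 7 | 2-[(R)-1-(tert-butyldimethylsilyloxy)-4-methylpent-3-enyl]-4a,8a-dihydronaphthalene-1,4,5,8-tetraone | CC(C)(C)[Si](C)(C)O[C@H](CC=C(C)C)C1=CC(=O)C2C(C1=O)C(=O)C=CC2=O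
F5 | step 7 | O-(tert-butyldimethylsilyl)shikonin | CC(C)(C)[Si](C)(C)O[C@H](CC=C(C)C)C1=CC(=O)c2c(O)ccc(O)c2C1=O
F6 | step 7 | shikonin | O[C@H](CC=C(C)C)C1=CC(=O)c2c(O)ccc(O)c2C1=O
F7 | step 5 | (3-bromo-4-methoxyphenoxy)(tert-butyl)dimethylsilane | COc1ccc(O[Si](C)(C)C(C)(C)C)cc1Br
F8 | step 5 | [5-(tert-butyldimethylsilyloxy)-2-methoxyphenyl]lithium | COc1ccc(O[Si](C)(C)C(C)(C)C)cc1[Li]
F9 | step 5 | chelated tetrahedral lithium adduct of F8 and 3 | COc1ccc(O[Si](C)(C)C(C)(C)C)cc1C(O[Li])(CC=C(C)C)N(C)OC
F10 | step 5 | 1-[5-(tert-butyldimethylsilyloxy)-2-methoxyphenyl]-4-methylpent-3-en-1-one | COc1ccc(O[Si](C)(C)C(C)(C)C)cc1C(=O)CC=C(C)C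
F11 | step 5 | (R)-1-[5-(tert-butyldimethylsilyloxy)-2-methoxyphenyl]-4-methylpent-3-en-1-ol | O[C@H](CC=C(C)C)c1cc(O[Si](C)(C)C(C)(C)C)ccc1OC
F12 | step 5 | (R)-1-[5-(tert-butyldimethylsilyloxy)-2-methoxyphenyl]-4-methylpent-3-enyl butyrate | CCCC(=O)O[C@H](CC=C(C)C)c1cc(O[Si](C)(C)C(C)(C)C)ccc1OC
F13 | step 5 | (R)-1-(5-hydroxy-2-methoxyphenyl)-4-methylpent-3-enyl butyrate | CCCC(=O)O[C@H](CC=C(C)C)c1cc(O)ccc1OC
F14 | step 3 | lithium (2,5-dimethoxyphenyl)(dimethylamino)methanolate | COc1ccc(OC)c(C(O[Li])N(C)C)c1
F15 | step 3 | 2,5-dimethoxybenzaldehyde | COc1ccc(OC)c(C=O)c1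
F16 | step 3 | (R)-1-(2,5-dimethoxyphenyl)but-3-en-1-ol | O[C@H](CC=C)c1cc(OC)ccc1OC
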